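- The pitfall is to hold the end ratio of other capture product to target against the charges, as if c(first nucleophile) stood still: in the spring run, target took 3.70 mM of the 10 mM charged.

in all of them: substrate 20 mM

| flask | first nucleophile | second nucleophile | protic impurity | remark | time |
|---|---|---|---|---|---|
| spring | 10 mM | 25 mM | 4 mM | run made earlier |  |
| midnight | 10 mM | 40 mM | 4 mM | run made earlier |  |
| flask | 10.0 mM | 18.0 mM | 4.00 mM |  | 15 d |

| run | time / d | other capture product / % | target / % |
|---|---|---|---|
| spring | 0.625 | 9.8 | 13.3 |
| spring | 1.67 | 13.3 | 17.7 |
| spring | 4.00 | 13.9 | 18.7 |
| spring | 10.0 | 14.1 | 18.5 |
| midnight | 1.04 | 17.7 | 14.8 |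
| midnight | 3.00 | 20.9 | 17.2 |
| midnight | 6.00 | 21.1 | 16.9 |
| midnight | 10.0 | 20.3 | 16.8 |

(standard deviation of a reading: 0.3 percentage points)

- steps under discussion: substrate -> intermediate; first nucleophile + intermediate -> target; second nucleophile + intermediate -> other capture product; intermediate -> solvolysis product; second nucleophile + protic impurity -> quenched reagent

- share of other capture product in other capture product plus target at 1.5 h
- share of other capture product in other capture product plus target at 20 h
- share of other capture product in other capture product plus target at 15 d

- So I write the balance of the nucleophile charged in the smaller amount: on my reckoning, mean c(first nucleophile) is its charge less half the target formed, 8.15 mM in the spring run.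
- For mean c(second nucleophile) in the spring run I subtract half of the other capture product and of the protic impurity, which gives 21.6 mM.
- The end ratio times mean c(first nucleophile) over mean c(second nucleophile) reads 0.288 in the spring run and 0.279 in the midnight run.
- I carry their mean, the selectivity factor s, 0.284.
- At the charges of the new flask, s gives a ratio of 0.510, a share of 33.8%.
- Assuming target in the new flask ends as in the spring run, the means give a ratio of 0.524, a late share of 34.4%.
- That drift is 0.60 percentage points, so I leave the recipe as it is and plan one late sample instead of a series.
- The forecast says 33.9% at 1.5 h, 35.1% at 20 h and 35% at 15 d; of first-nucleophile depletion and quenching it writes: “These roughly cancel”. My late figure is lower than its 35%.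
- The flask gives 33.9% at 1.5 h, 35.1% at 20 h and 35.3% at 15 d, each inside the forecast's range and the last 0.90 points above my late figure.

    substrate → intermediate (k = 0.0780 /h)
    first nucleophile + intermediate → target (k = 120 /M/h)
    second nucleophile + intermediate → other capture product (k = 34.0 /M/h)
    intermediate → solvolysis product (k = 3.60 /h)
    second nucleophile + protic impurity → quenched reagent (k = 2.90 /M/h)

- At the charges of this flask, the intermediate's half-life by the step with first nucleophile alone is 0.58 h, shorter than the 1.1 h by the step with second nucleophile alone. Their ratio is 0.510.
- In the neighbour flask with 40 mM of first nucleophile, s at the charges gives a ratio of 0.128, a share of 11.3%; the computed share at 1.5 h is 11.3%.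

The numbers in the tables were computed for an exercise; the scatter is artificial.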